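**Retrosynthetic overview**

1. Daucane numbering is used: C-1 is the quaternary ring-fusion carbon (Me-15), C-4 the isopropyl carbinol, C-5 the ring-fusion CH, C-6 the CH–O–aroyl carbon, C-8=C-9 the alkene (Me-14 on C-8), C-10 the CH–O–isovaleryl carbon. The two esters are cut first, which leads back to enone diol 19 (4,6-dihydroxy, C-10 ketone).
2. Key disconnection: C-1–C-5 and C-8=C-9 of 19 are cut together. The precursor is the monocyclic 2-methylidene-oxane 15, in which O-4 is tied to C-10, C-5/C-6 are a cis-epoxide and C-8 is a ketal.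
3. Enabling feature: on the five-membered ring (C-1 to C-5) O-4 and C-10 are 1,3-cis while C-6 is trans to both, and C-6, C-8 and C-10 are 1,3-related oxidised carbons. C-10 can therefore hang on O-4 as a six-membered cyclic enol ether that holds its nucleophilic carbon C-1 over C-5, and the seven-membered ring can close by an aldol-type condensation of C-9 onto C-8.
4. 15 comes from (R)-terpinen-4-ol, whose six ring carbons become C-10, C-1, C-2, C-3, C-4 and C-5. The C-10–C-5 ring bond is cut (hydroboration, oxidation, enol silane ozonolysis), C-6 to C-8 are added by a Z-selective Wittig reaction, and a substrate-controlled epoxidation sets C-5/C-6.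
5. Ring order: the terpene six-membered ring is opened and a temporary oxanone ring (O-4–C-10) is closed. In the key step the five-membered carbocycle forms first, the temporary ring is released, and the seven-membered ring closes last.

Key step: step 10

Remark on configuration: read from the SMILES, the rings are trans-fused; 4-OH, H-5, C-10 and O-10 lie on one face, and the isopropyl group, Me-15, C-6 and O-6 on the other.

Assumption: (R)-terpinen-4-ol is used enantiomerically pure. Compounds 3 to 15 are mixtures of epimers at the methyl-bearing carbon that becomes C-1 (3 and 4 also at the neighbouring carbon); this does not matter, because C-1 is trigonal in 16.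

**Step 1**
Reactants: 1 (R)-terpinen-4-ol
Product: 2 triethylsilyl ether of terpinen-4-ol
Conditions: Et3SiOTf, 2,6-lutidine, CH2Cl2, 0 °C → rt
Reagents that add atoms: triethylsilyl trifluoromethanesulfonate CC[Si](CC)(CC)OS(=O)(=O)C(F)(F)F
Why: Silylation of the tertiary alcohol with a silyl triflate blocks the retro-aldol and elimination pathways that a free 3-hydroxy ketone would open in steps 3 and 4.

**Step 2**
Reactants: 2 triethylsilyl ether of terpinen-4-ol
Product: 4 2-methyl-5-(propan-2-yl)-5-(triethylsilyloxy)cyclohexan-1-ol, via alkylborane 3 (not isolated)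
Conditions: BH3·THF, THF, 0 °C → rt; then NaOH, H2O2, 0 °C → rt
Reagents that add atoms: hydrogen peroxide OO
Why: Brown hydroboration–oxidation puts the oxygen on the less substituted alkene carbon (anti-Markovnikov, syn addition), and the two new centres need no control because one becomes a ketone and the other becomes trigonal later.

**Step 3**
Reactants: 4 2-methyl-5-(propan-2-yl)-5-(triethylsilyloxy)cyclohexan-1-ol
Product: 5 2-methyl-5-(propan-2-yl)-5-(triethylsilyloxy)cyclohexan-1-one
Conditions: Dess–Martin periodinane, CH2Cl2, rt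
Reagents that add atoms: none
Why: Dess–Martin oxidation of the secondary alcohol is mild enough to leave the tertiary silyl ether intact.

**Step 4**
Reactants: 5 2-methyl-5-(propan-2-yl)-5-(triethylsilyloxy)cyclohexan-1-one
Product: 7 less substituted trimethylsilyl enol ether, via lithium enolate 6 (not isolated)
Conditions: LiN(i-Pr)2 (commercial solution), Me3SiCl present from the start, THF, −78 °C → 0 °C
Reagents that add atoms: chlorotrimethylsilane C[Si](C)(C)Cl
Why: Kinetic enolate formation removes a proton from the ring methylene and not from the methyl-bearing methine, and the in situ silyl trap should intercept the enolate before the 3-silyloxy group is eliminated.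

**Step 5**
Reactants: 7 less substituted trimethylsilyl enol ether
Product: 9 lactone aldehyde 5-methyl-6-oxo-2-(propan-2-yl)oxane-2-carbaldehyde, via silyloxy aldehyde acid 8 (not isolated)
Conditions: O3, CH2Cl2, −78 °C; PPh3, −78 °C → rt; then CF3CO2H, H2O, THF, rt, toluene azeotrope
Reagents that add atoms: ozone [O-][O+]=O
Why: Ozonolysis of the enol silane gives a carboxylic acid at the oxygen-bearing carbon and an aldehyde at the other, and acid then removes the triethylsilyl group so that the tertiary hydroxy acid lactonises while the non-enolisable aldehyde survives.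

**Step 6**
Reactants: 10 2-(2-bromoethyl)-2-methyl-1,3-dioxolane
Product: 11 [2-(2-methyl-1,3-dioxolan-2-yl)ethyl]triphenylphosphonium bromide
Conditions: PPh3, MeCN, reflux
Reagents that add atoms: triphenylphosphine c1ccc(cc1)P(c1ccccc1)c1ccccc1
Why: SN2 quaternisation of the phosphine by the primary bromide gives the Wittig salt.

**Step 7**
Reactants: 9 lactone aldehyde; 11 phosphonium bromide
Product: 13 Z-alkene lactone, via phosphonium ylide 12 (not isolated)
Conditions: 11, NaN(SiMe3)2, THF, −78 °C → 0 °C; then 9, −78 °C → rt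
Reagents that add atoms: none
Why: The salt-free Wittig reaction of a non-stabilised ylide with an aldehyde should give the Z-alkene under kinetic control, the aldehyde reacting much faster than the lactone carbonyl.

**Step 8**
Reactants: 13 Z-alkene lactone
Product: 14 cis-epoxy lactone
Conditions: m-CPBA, CH2Cl2, 0 °C → rt
Reagents that add atoms: 3-chloroperoxybenzoic acid OOC(=O)c1cccc(Cl)c1
Why: Prilezhaev epoxidation is stereospecific (Z-alkene to cis-epoxide), and allylic 1,3-strain should place the ring oxygen of the quaternary centre in the alkene plane so that the peracid approaches anti to the isopropyl group, which is the face needed for C-5 and C-6.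

**Step 9**
Reactants: 14 cis-epoxy lactone
Product: 15 2-methylidene-oxane (exocyclic enol ether)
Conditions: Cp2TiMe2, toluene, 70 °C, dark
Reagents that add atoms: dimethyltitanocene C[Ti](C)(C1C=CC=C1)C1C=CC=C1
Why: Petasis methylenation converts the lactone carbonyl into the enol ether through Cp2Ti=CH2 under neutral conditions that the epoxide and the ketal should tolerate.

**Step 10**
Reactants: 15 2-methylidene-oxane (exocyclic enol ether)
Product: 19 enone diol 4,6-dihydroxydauc-8-en-10-one, via endocyclic enol ether 16 (not isolated), via bridged methyl ketal 17 (not isolated), via ring-opened methyl enol ether 18 (not isolated)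
Conditions: Me3SiOTf (3.3 equiv), Me3SiOMe (1.5 equiv), 2,6-di-tert-butyl-4-methylpyridine (3.5 equiv), CH2Cl2, −78 → −20 °C; then 1 M HCl, THF, 0 °C
Reagents that add atoms: water O
Why: Proposed new method: the pyridinium triflate formed in situ equilibrates 15 with the endocyclic enol ether 16, and Me3SiOTf activates the cis-epoxide, which the nucleophilic enol ether carbon C-1 opens at C-5 with inversion; Me3SiOMe traps the resulting 2-oxabicyclo[2.2.1]heptyl oxocarbenium ion as ketal 17. Re-ionisation of 17 with cleavage of the strained O-4–C-10 bond and loss of a proton gives enol ether 18, whose C-9 adds to the oxocarbenium ion formed from the dioxolane at C-8; loss of the silylated glycol ether then gives a conjugated oxocarbenium ion that aqueous acid hydrolyses to the C-8=C-9 enone while the silyl ethers are cleaved. The closest known reactions are the Lewis acid mediated opening of epoxides by enol ethers, the terpinyl-to-bornyl 1,4-bridging cyclisation and the Me3SiOTf mediated Mukaiyama-type aldol condensation of enol ethers with ketals; their combination in one flask and the ketal relay that releases the tether are the new part. The five-membered ring closes by 5-exo-tet attack across the six-membered enol ether (1,4-bridging), the seven-membered ring by a 7-(enolendo)-exo-trig addition followed by elimination. C-1 is controlled by the O-4–C-10 tether, which lets C-1 bond to C-5 only on the face of O-4 (C-10 cis to O-4, Me-15 cis to the isopropyl group), C-5 by inversion at the epoxide carbon, and C-6 is carried over from the epoxide. The step needs C-alkylation through C-1 and not C-9, and aldol closure from C-9 onto C-8: attack through C-9 would give a bridgehead oxocarbenium ion, C-10 is a neopentylic and poor electrophile, and closure of the C-8 side onto C-10 is barred inside the bridged ketal and would otherwise give a trans-fused bicyclo[3.3.0]octane.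

**Step 11**
Reactants: 19 enone diol
Product: 20 6-O-[4-(tert-butyldimethylsilyloxy)benzoyl] enone
Conditions: 4-(tert-butyldimethylsilyloxy)benzoic acid, EDC·HCl, DMAP, CH2Cl2, rt
Reagents that add atoms: 4-[(tert-butyldimethylsilyl)oxy]benzoic acid CC(C)(C)[Si](C)(C)Oc1ccc(cc1)C(O)=O
Why: Steglich esterification should acylate the secondary 6-hydroxyl only, because the tertiary 4-hydroxyl is too hindered.

**Step 12**
Reactants: 20 6-O-aroyl enone
Product: 21 10-alcohol (hydroxyl trans to Me-15)
Conditions: LiBH(s-Bu)3 (2.2 equiv), THF, −78 °C; aqueous NH4Cl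
Reagents that add atoms: none
Why: 1,2-Reduction of the 3,3-disubstituted enone by the bulky borohydride along the pseudo-equatorial trajectory (as in the reduction of 4,4-dimethyl-3-keto steroids to axial alcohols) should give the pseudo-axial 10-alcohol trans to Me-15, conjugate reduction being blocked by the substituents on C-8.

**Step 13**
Reactants: 21 10-alcohol
Product: 22 10-O-isovaleryl silyl-protected diester
Conditions: 3-methylbutanoic anhydride, DMAP (cat.), pyridine, rt → 40 °C
Reagents that add atoms: 3-methylbutanoic anhydride CC(C)CC(=O)OC(=O)CC(C)C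
Why: DMAP-catalysed acylation esterifies the secondary allylic alcohol and leaves the tertiary 4-hydroxyl free.

**Step 14**
Reactants: 22 silyl-protected diester
Product: 23 target CNP0086724.4
Conditions: Bu4NF, AcOH, THF, 0 °C
Reagents that add atoms: none
Why: Buffered fluoride cleaves the aryl silyl ether (desilylation) without touching the two esters or the tertiary alcohol.

**Compound list**

1 | (R)-terpinen-4-ol, (1R)-4-methyl-1-(propan-2-yl)cyclohex-3-en-1-ol | CC1=CC[C@@](O)(C(C)C)CC1 | starting material
2 | triethyl{[(1R)-4-methyl-1-(propan-2-yl)cyclohex-3-en-1-yl]oxy}silane | CC1=CC[C@@](O[Si](CC)(CC)CC)(C(C)C)CC1 | intermediate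
3 | [2-methyl-5-(propan-2-yl)-5-(triethylsilyloxy)cyclohexyl]borane, drawn as the monoalkylborane, silyloxy carbon as in 2 | CC1C(B)C[C@@](O[Si](CC)(CC)CC)(C(C)C)CC1 | intermediate (not isolated)
4 | 2-methyl-5-(propan-2-yl)-5-(triethylsilyloxy)cyclohexan-1-ol, silyloxy carbon as in 2, epimer mixture at C-1 and C-2 of the ring | CC1C(O)C[C@@](O[Si](CC)(CC)CC)(C(C)C)CC1 | intermediate
5 | 2-methyl-5-(propan-2-yl)-5-(triethylsilyloxy)cyclohexan-1-one, silyloxy carbon as in 2, 2-epimer mixture | CC1C(=O)C[C@@](O[Si](CC)(CC)CC)(C(C)C)CC1 | intermediate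
6 | lithium enolate of 5 on the methylene side | CC1C(O[Li])=C[C@@](O[Si](CC)(CC)CC)(C(C)C)CC1 | intermediate (not isolated)
7 | 6-methyl-3-(propan-2-yl)-3-(triethylsilyloxy)-1-(trimethylsilyloxy)cyclohex-1-ene | CC1C(O[Si](C)(C)C)=C[C@@](O[Si](CC)(CC)CC)(C(C)C)CC1 | intermediate
8 | 5-formyl-2,6-dimethyl-5-(triethylsilyloxy)heptanoic acid, C-5 as in 2, 2-epimer mixture | CC(CC[C@@](C=O)(C(C)C)O[Si](CC)(CC)CC)C(=O)O | intermediate (not isolated)
9 | (2S)-5-methyl-6-oxo-2-(propan-2-yl)oxane-2-carbaldehyde, 5-epimer mixture | CC1CC[C@@](C=O)(C(C)C)OC1=O | intermediate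
10 | 2-(2-bromoethyl)-2-methyl-1,3-dioxolane | CC1(CCBr)OCCO1 | starting material
11 | [2-(2-methyl-1,3-dioxolan-2-yl)ethyl]triphenylphosphonium bromide | CC1(CC[P+](c2ccccc2)(c2ccccc2)c2ccccc2)OCCO1.[Br-] | intermediate
12 | [2-(2-methyl-1,3-dioxolan-2-yl)ethylidene]triphenylphosphorane | CC1(CC=P(c2ccccc2)(c2ccccc2)c2ccccc2)OCCO1 | intermediate (not isolated)
13 | 3-methyl-6-[(1Z)-3-(2-methyl-1,3-dioxolan-2-yl)prop-1-en-1-yl]-6-(propan-2-yl)oxan-2-one, quaternary carbon as in 9, 3-epimer mixture | CC1CC[C@@](/C=C\CC2(C)OCCO2)(C(C)C)OC1=O | intermediate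
14 | 3-methyl-6-{cis-3-[(2-methyl-1,3-dioxolan-2-yl)methyl]oxiran-2-yl}-6-(propan-2-yl)oxan-2-one, epoxide oxygen on the alkene face anti to the isopropyl group | CC1CC[C@@]([C@@H]3O[C@@H]3CC2(C)OCCO2)(C(C)C)OC1=O | intermediate
15 | 3-methyl-2-methylidene-6-{cis-3-[(2-methyl-1,3-dioxolan-2-yl)methyl]oxiran-2-yl}-6-(propan-2-yl)oxane, stereocentres as in 14 | CC1CC[C@@]([C@@H]3O[C@@H]3CC2(C)OCCO2)(C(C)C)OC1=C | intermediate
16 | 5,6-dimethyl-2-{cis-3-[(2-methyl-1,3-dioxolan-2-yl)methyl]oxiran-2-yl}-2-(propan-2-yl)-3,4-dihydro-2H-pyran | CC1=C(C)O[C@]([C@@H]3O[C@@H]3CC2(C)OCCO2)(C(C)C)CC1 | intermediate (not isolated)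
17 | 3-methoxy-3,4-dimethyl-1-(propan-2-yl)-7-[2-(2-methyl-1,3-dioxolan-2-yl)-1-(trimethylsilyloxy)ethyl]-2-oxabicyclo[2.2.1]heptane, side chain on the one-carbon bridge pointing away from the oxygen bridge, either ketal epimer | COC1(C)O[C@]2(C(C)C)CC[C@@]1(C)[C@H]2[C@H](O[Si](C)(C)C)CC3(C)OCCO3 | intermediate (not isolated)
18 | cyclopentane carrying at C-1 methyl and 1-methoxyethenyl, at C-4 isopropyl and trimethylsilyloxy, at C-5 the chain CH(OSiMe3)CH2C(dioxolane)CH3; configuration as in the target | C=C(OC)[C@@]1(C)CC[C@](O[Si](C)(C)C)(C(C)C)[C@@H]1[C@H](O[Si](C)(C)C)CC2(C)OCCO2 | intermediate (not isolated)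
19 | 4,6-dihydroxydauc-8-en-10-one, 3,4-dihydroxy-6,8a-dimethyl-3-(propan-2-yl)-2,3,3a,4,5,8a-hexahydroazulen-8(1H)-one; trans-fused, 4-OH cis to H-5, 6-OH cis to Me-15 | CC1=CC(=O)[C@@]2(C)CC[C@](O)(C(C)C)[C@@H]2[C@H](O)C1 | intermediate
20 | 6-O-[4-(tert-butyldimethylsilyloxy)benzoyl] derivative of 19 | CC1=CC(=O)[C@@]2(C)CC[C@](O)(C(C)C)[C@@H]2[C@H](OC(=O)c2ccc(O[Si](C)(C)C(C)(C)C)cc2)C1 | intermediate
21 | 10-alcohol from 20, 10-OH trans to Me-15 and on the face of H-5 | CC1=C[C@@H](O)[C@@]2(C)CC[C@](O)(C(C)C)[C@@H]2[C@H](OC(=O)c2ccc(O[Si](C)(C)C(C)(C)C)cc2)C1 | intermediate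
22 | 10-O-(3-methylbutanoyl) derivative of 21 | CC1=C[C@@H](OC(=O)CC(C)C)[C@@]2(C)CC[C@](O)(C(C)C)[C@@H]2[C@H](OC(=O)c2ccc(O[Si](C)(C)C(C)(C)C)cc2)C1 | intermediate
23 | CNP0086724.4, 3-hydroxy-6,8a-dimethyl-8-(3-methylbutanoyloxy)-3-(propan-2-yl)-1,2,3,3a,4,5,8,8a-octahydroazulen-4-yl 4-hydroxybenzoate | CC1=C[C@@H](OC(=O)CC(C)C)[C@@]2(C)CC[C@](O)(C(C)C)[C@@H]2[C@H](OC(=O)c2ccc(O)cc2)C1 | target

**Step count and risks**

Total step count: 14. Longest linear sequence: 13 steps (1 to 23 through steps 1 to 5 and 7 to 14).

Steps most likely to fail: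

Step 10 (Proposed new method). The cascade may branch or stall: the activated epoxide may be opened by triflate or rearrange by hydride shift instead of being alkylated by C-1, the ketal relay may fail to release the O-4–C-10 bridge, or the aldol closure may take the wrong sense. The fallback sets out from 14 and makes the two bonds one after the other with known reactions. KN(SiMe3)2 in THF at 0 °C generates the lactone enolate, which opens the epoxide at C-5 (intramolecular enolate alkylation) to give the bridged lactone alcohol F1. Silylation (t-BuMe2SiOTf, 2,6-lutidine) gives the bridged lactone silyl ether F2, and Petasis methylenation (Cp2TiMe2, toluene, 70 °C) gives the bridged enol ether F3. Aqueous acid (1 M HCl, THF) hydrolyses the enol ether and the dioxolane and so releases the hydroxy diketone F4. Amine-catalysed intramolecular aldol condensation (pyrrolidine, AcOH, toluene, 60 °C) closes the seven-membered ring to the silyl enone F5, and HF·pyridine removes the silyl group; the route is rejoined at 19.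

Step 12. Hydride delivery to C-10 may show poor or reversed facial selectivity (attack anti to Me-15 gives the 10-epimer), or conjugate reduction may compete. The fallback sets out from 20: Luche reduction (NaBH4, CeCl3·7H2O, MeOH, −78 °C), in which hydride is expected to come anti to Me-15, gives the 10-epimeric allylic alcohol F6. Mitsunobu esterification with 3-methylbutanoic acid (PPh3, diisopropyl azodicarboxylate, toluene, 0 °C → rt) then installs the isovalerate with inversion at C-10; the route is rejoined at 22.

Step 8. The quaternary centre may discriminate poorly between the two alkene faces in the peracid epoxidation. The fallback sets out from 13 and replaces substrate control by reagent control. Thiyl-radical equilibration (PhSSPh, hν, benzene) gives the E-alkene lactone F7. Shi epoxidation (the Shi ketone enantiomer derived from L-sorbose, chosen by the spiro transition-state model; 2KHSO5·KHSO4·K2SO4, K2CO3, MeCN–CH2(OMe)2–H2O, 0 °C) gives the trans-epoxy lactone F8, with C-5 as in 14 and C-6 inverted. Petasis methylenation gives the enol ether F9, and the conditions of step 10 give the 6-epimeric enone diol F10. Mitsunobu esterification with 4-(tert-butyldimethylsilyloxy)benzoic acid (PPh3, diisopropyl azodicarboxylate) inverts C-6; the route is rejoined at 20.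

**Further compounds**

F1 | step 10 | 7-[1-hydroxy-2-(2-methyl-1,3-dioxolan-2-yl)ethyl]-4-methyl-1-(propan-2-yl)-2-oxabicyclo[2.2.1]heptan-3-one | O=C1O[C@]2(C(C)C)CC[C@@]1(C)[C@H]2[C@H](O)CC3(C)OCCO3
F2 | step 10 | tert-butyldimethylsilyl ether of F1 | O=C1O[C@]2(C(C)C)CC[C@@]1(C)[C@H]2[C@H](O[Si](C)(C)C(C)(C)C)CC3(C)OCCO3
F3 | step 10 | 3-methylidene analogue of F2 (bridged enol ether) | C=C1O[C@]2(C(C)C)CC[C@@]1(C)[C@H]2[C@H](O[Si](C)(C)C(C)(C)C)CC3(C)OCCO3
F4 | step 10 | cyclopentane hydroxy diketone: C-1 acetyl and methyl, C-4 hydroxyl and isopropyl, C-5 chain CH(OSi-t-BuMe2)CH2C(=O)CH3 | CC(=O)[C@@]1(C)CC[C@](O)(C(C)C)[C@@H]1[C@H](O[Si](C)(C)C(C)(C)C)CC(C)=O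
F5 | step 10 | 6-O-tert-butyldimethylsilyl ether of 19 | CC1=CC(=O)[C@@]2(C)CC[C@](O)(C(C)C)[C@@H]2[C@H](O[Si](C)(C)C(C)(C)C)C1
F6 | step 12 | 10-epimer of 21 (10-OH cis to Me-15) | CC1=C[C@H](O)[C@@]2(C)CC[C@](O)(C(C)C)[C@@H]2[C@H](OC(=O)c2ccc(O[Si](C)(C)C(C)(C)C)cc2)C1
F7 | step 8 | E-isomer of 13 | CC1CC[C@@](/C=C/CC2(C)OCCO2)(C(C)C)OC1=O
F8 | step 8 | trans-epoxy lactone, C-5 as in 14 and C-6 inverted | CC1CC[C@@]([C@@H]3O[C@H]3CC2(C)OCCO2)(C(C)C)OC1=O
F9 | step 8 | 2-methylidene-oxane from F8 | CC1CC[C@@]([C@@H]3O[C@H]3CC2(C)OCCO2)(C(C)C)OC1=C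
F10 | step 8 | 6-epimer of 19 | CC1=CC(=O)[C@@]2(C)CC[C@](O)(C(C)C)[C@@H]2[C@@H](O)C1
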